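**Retrosynthetic overview**

1. Isogoiazensolide ⇐ its C5 4-methoxybenzyl ether (final deprotection only).
2. That ether ⇐ an acyclic 2-bromoalkene / tertiary propargylic alcohol plus CO: one palladium-catalysed carbonylative operation supplies C3 and closes the ten-membered carbocycle and the 3(2H)-furanone together.
3. Acyclic precursor ⇐ chromium allylation (C7–C8) of a hydroxy-alkynal (C8–C10, C14, C1, C2) with a 3-(bromomethyl)butenolide (C4–C7, C11–C13, C15). This sets C7 and C8 and unveils the α-methylene lactone; the C8 methacrylate follows.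
4. Butenolide ⇐ ring-closing metathesis ⇐ Sharpless kinetic resolution of 2-bromopenta-1,4-dien-3-ol (C5, C6). Hydroxy-alkynal ⇐ (S)-lactic acid by Seebach allylation (C10).
5. Ring order: butenolide, then α-methylene γ-lactone (allylic transposition in the allylation), then ten-membered ring and furanone in one operation.

Assumption: germacrane numbering (C1–C15, lactone C6–O–C12, ester on C8) is used for positions, and 2-bromoacrolein is taken as a purchased starting material.

**Route**

Step 1
Reactants: 1 (S)-lactic acid; 2 pivalaldehyde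
Product: 3 (2S,5S)-2-tert-butyl-5-methyl-1,3-dioxolan-4-one
Conditions: TsOH·H2O (cat.), H2SO4 (cat.), pentane, reflux (Dean–Stark); recrystallisation from pentane at −78 °C
Reagents that add atoms: 2 pivalaldehyde, CC(C)(C)C=O
Why: Acid-catalysed acetalisation (Seebach self-regeneration of stereocentres) keeps the lactate centre, and crystallisation gives the cis acetal, whose new acetal centre will relay the configuration.

Step 2
Reactants: 3 (2S,5S)-2-tert-butyl-5-methyl-1,3-dioxolan-4-one; 4 allyl bromide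
Product: 5 (2S,5R)-2-tert-butyl-5-methyl-5-(prop-2-en-1-yl)-1,3-dioxolan-4-one
Conditions: LiN(iPr)2, THF, −78 °C; then 4, −78 → −30 °C
Reagents that add atoms: 4 allyl bromide, C=CCBr
Why: Enolate alkylation occurs anti to the tert-butyl group, so the quaternary centre is rebuilt with overall retention and becomes the (R)-configured C10.

Step 3
Reactants: 5 (2S,5R)-2-tert-butyl-5-methyl-5-(prop-2-en-1-yl)-1,3-dioxolan-4-one; 6 dimethyl (1-diazo-2-oxopropyl)phosphonate
Product: 8 (R)-3-methylhex-5-en-1-yn-3-ol, via dioxolanol 7 (not isolated)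
Conditions: iBu2AlH (1.1 equiv), CH2Cl2, −78 °C; then MeOH, K2CO3, 6 (2.5 equiv), −78 °C → rt
Reagents that add atoms: 6 dimethyl (1-diazo-2-oxopropyl)phosphonate, CC(=O)C(=[N+]=[N-])P(=O)(OC)OC
Why: Hydride reduction stops at the lactol, basic methanol releases the α-hydroxy aldehyde, and Ohira–Bestmann (Seyferth–Gilbert) homologation gives the terminal alkyne; the quaternary centre has no α-hydrogen and cannot epimerise.

Step 4
Reactants: 8 (R)-3-methylhex-5-en-1-yn-3-ol; 9 ozone
Product: 10 (R)-3-hydroxy-3-methylpent-4-ynal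
Conditions: O3, CH2Cl2, −78 °C (Sudan red 7B end point); then PPh3, −78 °C → rt; used crude
Reagents that add atoms: 9 ozone, [O-][O+]=O
Why: Ozonolysis with reductive work-up cleaves the terminal alkene much faster than the terminal alkyne when stopped at the indicator end point; C10 is untouched.

Step 5
Reactants: 11 2-bromoprop-2-enal; 12 vinylmagnesium bromide
Product: 13 racemic 2-bromopenta-1,4-dien-3-ol
Conditions: 12 (1.05 equiv), THF, −78 °C; aq. NH4Cl
Reagents that add atoms: 12 vinylmagnesium bromide, C=C[Mg]Br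
Why: Grignard 1,2-addition to the enal at low temperature gives the bis-allylic alcohol, racemic at this stage.

Step 6
Reactants: 13 racemic 2-bromopenta-1,4-dien-3-ol; 14 tert-butyl hydroperoxide
Product: 15 (S)-2-bromo-1-[(S)-oxiran-2-yl]prop-2-en-1-ol
Conditions: Ti(OiPr)4 (0.2 equiv), D-(−)-diisopropyl tartrate (0.24 equiv), 14 (0.55 equiv), 4 Å molecular sieves, CH2Cl2, −20 °C, stopped near 50% conversion
Reagents that add atoms: 14 tert-butyl hydroperoxide, CC(C)(C)OO
Why: Sharpless asymmetric epoxidation run as a kinetic resolution epoxidises the (S)-alcohol fast, only on the unsubstituted vinyl group (the 2-bromovinyl group is too electron-poor), and gives the erythro epoxy alcohol, which sets C5 and C6 (maximum yield 50%).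

Step 7
Reactants: 15 (S)-2-bromo-1-[(S)-oxiran-2-yl]prop-2-en-1-ol; 16 4-methoxybenzyl chloride
Product: 17 (S)-2-[(S)-2-bromo-1-[(4-methoxyphenyl)methoxy]prop-2-en-1-yl]oxirane
Conditions: NaH, 16, Bu4NI (cat.), THF/DMF, −20 → 0 °C
Reagents that add atoms: 16 4-methoxybenzyl chloride, COc1ccc(CCl)cc1
Why: Williamson etherification under aprotic conditions is faster than Payne rearrangement and installs a C5 ether that cannot migrate in later alkoxide steps.

Step 8
Reactants: 17 (S)-2-[(S)-2-bromo-1-[(4-methoxyphenyl)methoxy]prop-2-en-1-yl]oxirane; 18 trimethylsulfonium iodide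
Product: 19 (3S,4S)-5-bromo-4-[(4-methoxyphenyl)methoxy]hexa-1,5-dien-3-ol
Conditions: 18 (3 equiv), n-BuLi (2.9 equiv), THF, −10 °C; then 17, −10 °C → rt
Reagents that add atoms: 18 trimethylsulfonium iodide, C[S+](C)C.[I-]
Why: Dimethylsulfonium methylide opens the terminal epoxide carbon (C7) and the betaine eliminates to the allylic alcohol (epoxide-to-allylic-alcohol homologation), so the C6–O bond and its configuration are untouched.

Step 9
Reactants: 19 (3S,4S)-5-bromo-4-[(4-methoxyphenyl)methoxy]hexa-1,5-dien-3-ol; 20 2-(bromomethyl)prop-2-enoic acid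
Product: 21 (3S,4S)-5-bromo-4-[(4-methoxyphenyl)methoxy]hexa-1,5-dien-3-yl 2-(bromomethyl)prop-2-enoate
Conditions: 20, N,N'-dicyclohexylcarbodiimide, DMAP (5 mol%), CH2Cl2, 0 °C
Reagents that add atoms: 20 2-(bromomethyl)prop-2-enoic acid, C=C(CBr)C(=O)O
Why: Steglich esterification acylates the only free hydroxyl (C6–OH) without touching a stereocentre.

Step 10
Reactants: 21 (3S,4S)-5-bromo-4-[(4-methoxyphenyl)methoxy]hexa-1,5-dien-3-yl 2-(bromomethyl)prop-2-enoate
Product: 22 (S)-5-[(S)-2-bromo-1-[(4-methoxyphenyl)methoxy]prop-2-en-1-yl]-3-(bromomethyl)furan-2(5H)-one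
Conditions: second-generation Grubbs catalyst RuCl2(=CHPh)(H2IMes)(PCy3) (5 mol%), toluene (5 mM), 80 °C
Reagents that add atoms: none
Why: Ring-closing metathesis loads on the monosubstituted alkene and closes onto the acrylate to give the butenolide; the 2-bromoalkene is inert to metathesis and C5/C6 are untouched.

Step 11
Reactants: 22 (S)-5-[(S)-2-bromo-1-[(4-methoxyphenyl)methoxy]prop-2-en-1-yl]-3-(bromomethyl)furan-2(5H)-one; 10 (R)-3-hydroxy-3-methylpent-4-ynal
Product: 23 (4R,5S)-5-[(S)-2-bromo-1-[(4-methoxyphenyl)methoxy]prop-2-en-1-yl]-4-[(1S,3R)-1,3-dihydroxy-3-methylpent-4-yn-1-yl]-3-methylideneoxolan-2-one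
Conditions: CrCl2 (4 equiv, nickel-free), 10 (1.5 equiv), THF, 0 °C → rt; aq. NH4Cl
Reagents that add atoms: none
Why: In this Nozaki–Hiyama allylation divalent chromium inserts only into the allylic C–Br bond, and the allylchromium adds through a chair Zimmerman–Traxler transition state at C7 anti to the C6 side chain (trans lactone, 7R); its ring-fixed E-type geometry gives the 7,8-anti adduct (8S) and unveils the α-methylene lactone.

Step 12
Reactants: 23 (the diol from step 11); 24 methacrylic anhydride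
Product: 25 (1S,3R)-1-[(2S,3R)-2-[(S)-2-bromo-1-[(4-methoxyphenyl)methoxy]prop-2-en-1-yl]-4-methylidene-5-oxooxolan-3-yl]-3-hydroxy-3-methylpent-4-yn-1-yl 2-methylprop-2-enoate
Conditions: 24 (3 equiv), Et3N, DMAP (0.2 equiv), CH2Cl2, 0 °C → rt
Reagents that add atoms: 24 methacrylic anhydride, C=C(C)C(=O)OC(=O)C(C)=C
Why: DMAP-catalysed acylation takes the secondary C8–OH, while the tertiary propargylic C10–OH is too hindered to react.

Step 13
Reactants: 25 (the methacrylate from step 12); 26 carbon monoxide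
Product: 28 5-O-(4-methoxybenzyl)isogoiazensolide, via macrocyclic ynone 27 (not isolated)
Conditions: PdCl2(PPh3)2 (10 mol%), Et3N (5 equiv), CO (10 atm), CO2 (10 atm), MeCN, 80 °C; 25 added by syringe pump over 12 h (final 1 mM)
Reagents that add atoms: 26 carbon monoxide, [C-]#[O+]
Why: Proposed new method: zerovalent palladium adds to the 2-bromoalkene and CO insertion gives an acryloyl-palladium species; direct non-carbonylative closure would be a strained nine-membered enyne, so the acyl group is passed to the tethered terminal alkyne (copper-free Sonogashira-type alkynyl transfer and reductive elimination, or anti attack of the in-situ carbonate on the palladium-bound alkyne), closing the ten-membered ring as ynone 27; CO2 then turns the C10 alkoxide into a carbonate that adds 5-exo to the ynone and, after loss of CO2 and cyclodehydration, leaves the C10 oxygen on C3 as the 3(2H)-furanone; the closest known reactions are the intermolecular palladium-catalysed carbonylative coupling of aryl or vinyl halides with tertiary propargylic alcohols under CO/CO2, which gives 3(2H)-furanones directly, and carbonylative macrocyclisations of vinyl halides and triflates; no stereocentre is formed or touched.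

Step 14
Reactants: 28 5-O-(4-methoxybenzyl)isogoiazensolide
Product: 29 isogoiazensolide
Conditions: DDQ (1.5 equiv), CH2Cl2/pH 7 phosphate buffer (10:1), 0 °C
Reagents that add atoms: none
Why: Oxidative 4-methoxybenzyl ether cleavage (benzylic hydride abstraction by DDQ, then hydrolysis) frees the C5–OH under neutral conditions that spare the methacrylate, the α-methylene lactone and the dienone.

**Compound list**

1 | (S)-lactic acid | C[C@H](O)C(=O)O | starting material
2 | pivalaldehyde | CC(C)(C)C=O | starting material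
3 | (2S,5S)-2-tert-butyl-5-methyl-1,3-dioxolan-4-one | C[C@@H]1O[C@H](C(C)(C)C)OC1=O | intermediate
4 | allyl bromide | C=CCBr | starting material
5 | (2S,5R)-2-tert-butyl-5-methyl-5-(prop-2-en-1-yl)-1,3-dioxolan-4-one | C[C@]1(CC=C)O[C@H](C(C)(C)C)OC1=O | intermediate
6 | dimethyl (1-diazo-2-oxopropyl)phosphonate | CC(=O)C(=[N+]=[N-])P(=O)(OC)OC | starting material
7 | (2S,5R)-2-tert-butyl-5-methyl-5-(prop-2-en-1-yl)-1,3-dioxolan-4-ol (C4 epimers, present as aluminium alkoxide) | C[C@]1(CC=C)O[C@H](C(C)(C)C)OC1O | intermediate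
8 | (R)-3-methylhex-5-en-1-yn-3-ol | C=CC[C@@](C#C)(C)O | intermediate
9 | ozone | [O-][O+]=O | starting material
10 | (R)-3-hydroxy-3-methylpent-4-ynal | O=CC[C@@](C#C)(C)O | intermediate
11 | 2-bromoprop-2-enal (2-bromoacrolein) | C=C(Br)C=O | starting material
12 | vinylmagnesium bromide | C=C[Mg]Br | starting material
13 | racemic 2-bromopenta-1,4-dien-3-ol | C=CC(O)C(Br)=C | intermediate
14 | tert-butyl hydroperoxide | CC(C)(C)OO | starting material
15 | (S)-2-bromo-1-[(S)-oxiran-2-yl]prop-2-en-1-ol | C=C(Br)[C@@H](O)[C@H]1OC1 | intermediate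
16 | 4-methoxybenzyl chloride | COc1ccc(CCl)cc1 | starting material
17 | (S)-2-[(S)-2-bromo-1-[(4-methoxyphenyl)methoxy]prop-2-en-1-yl]oxirane | C=C(Br)[C@@H](OCc1ccc(OC)cc1)[C@H]1OC1 | intermediate
18 | trimethylsulfonium iodide | C[S+](C)C.[I-] | starting material
19 | (3S,4S)-5-bromo-4-[(4-methoxyphenyl)methoxy]hexa-1,5-dien-3-ol | C=C(Br)[C@@H](OCc1ccc(OC)cc1)[C@H](C=C)O | intermediate
20 | 2-(bromomethyl)prop-2-enoic acid | C=C(CBr)C(=O)O | starting material
21 | (3S,4S)-5-bromo-4-[(4-methoxyphenyl)methoxy]hexa-1,5-dien-3-yl 2-(bromomethyl)prop-2-enoate | C=C(Br)[C@@H](OCc1ccc(OC)cc1)[C@H](C=C)OC(=O)C(=C)CBr | intermediate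
22 | (S)-5-[(S)-2-bromo-1-[(4-methoxyphenyl)methoxy]prop-2-en-1-yl]-3-(bromomethyl)furan-2(5H)-one | C=C(Br)[C@@H](OCc1ccc(OC)cc1)[C@H]1OC(=O)C(CBr)=C1 | intermediate
23 | (4R,5S)-5-[(S)-2-bromo-1-[(4-methoxyphenyl)methoxy]prop-2-en-1-yl]-4-[(1S,3R)-1,3-dihydroxy-3-methylpent-4-yn-1-yl]-3-methylideneoxolan-2-one | C=C(Br)[C@@H](OCc1ccc(OC)cc1)[C@H]1OC(=O)C(=C)[C@@H]1[C@@H](O)C[C@@](C#C)(C)O | intermediate
24 | methacrylic anhydride | C=C(C)C(=O)OC(=O)C(C)=C | starting material
25 | (1S,3R)-1-[(2S,3R)-2-[(S)-2-bromo-1-[(4-methoxyphenyl)methoxy]prop-2-en-1-yl]-4-methylidene-5-oxooxolan-3-yl]-3-hydroxy-3-methylpent-4-yn-1-yl 2-methylprop-2-enoate | C=C(Br)[C@@H](OCc1ccc(OC)cc1)[C@H]1OC(=O)C(=C)[C@@H]1[C@@H](OC(=O)C(C)=C)C[C@@](C#C)(C)O | intermediate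
26 | carbon monoxide | [C-]#[O+] | starting material
27 | macrocyclic ynone: ten-membered carbocycle of 28 with free C10–OH, C1≡C2 triple bond and C3 ketone (5R,6S,7R,8S,10R) | C=C(C)C(=O)O[C@H]1C[C@@](C)(O)C#CC(=O)C(=C)[C@@H](OCc2ccc(OC)cc2)[C@H]2OC(=O)C(=C)[C@@H]21 | intermediate
28 | 5-O-(4-methoxybenzyl)isogoiazensolide (5R,6S,7R,8S,10R) | C=C(C)C(=O)O[C@H]1C[C@@]2(C)OC(=CC2=O)C(=C)[C@@H](OCc3ccc(OC)cc3)[C@H]2OC(=O)C(=C)[C@@H]21 | intermediate
29 | isogoiazensolide (5R,6S,7R,8S,10R) | C=C(C)C(=O)O[C@H]1C[C@@]2(C)OC(=CC2=O)C(=C)[C@@H](O)[C@H]2OC(=O)C(=C)[C@@H]21 | target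

**Step count and risks**

Total step count: 14 (west branch steps 1–4, east branch steps 5–10, union and endgame steps 11–14). Longest linear sequence: 10 steps (5–14).

The three steps most likely to fail:

1. Step 13 (carbonylative macrocyclisation and furanone annulation). It has no macrocyclic precedent. Oligomerisation, Heck attack of the vinylpalladium on the α-methylene lactone, and double-bond migration under the basic, hot conditions are the likely failure modes. Fallback: install C3 before the ring closure and close the C3–C4 bond by a Nozaki–Hiyama–Kishi reaction. It sets out from 8. EtMgBr (2.1 equiv) then HC(OEt)3 gives (R)-1,1-diethoxy-4-methylhept-6-en-2-yn-4-ol F1. Ozonolysis as in step 4 gives (R)-6,6-diethoxy-3-hydroxy-3-methylhex-4-ynal F2. CrCl2 allylation with 22 as in step 11 gives the 3,3-diethoxyprop-1-ynyl analogue of 23 F3. Methacrylic anhydride as in step 12 gives the 3,3-diethoxyprop-1-ynyl analogue of 25 F4. Aqueous formic acid releases the ynal analogue of 25 F5. CrCl2 with NiCl2 (cat.) in DMSO/THF at high dilution couples the 2-bromoalkene with the ynal to give the macrocyclic C3 propargylic alcohol F6 (C3 epimers). MnO2 oxidises this to ynone 27, where the fallback comes back to the route; 27 is then cycloisomerised to 28 with Ph3PAuNTf2 (cat.) in wet toluene.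

2. Step 11 (chromium allylation). Aldehyde 10 is a retro-aldol-prone β-hydroxy aldehyde, the C8 configuration rests on the chair transition state, and the product can translactonise. Fallback: replace the reductive chromium allylation by an allylboration with an isolated reagent. It sets out from 22. Pd2(dba)3 (cat.) and B2pin2 in DMSO at rt convert the allylic bromide, which reacts far faster than the 2-bromoalkene, into (S)-5-[(S)-2-bromo-1-[(4-methoxyphenyl)methoxy]prop-2-en-1-yl]-3-[(4,4,5,5-tetramethyl-1,3,2-dioxaborolan-2-yl)methyl]furan-2(5H)-one F7. This boronate and 10 in toluene at rt react through a closed chair transition state, and aqueous work-up of the borate returns the route to 23.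

3. Step 10 (ring-closing metathesis of the 2-(bromomethyl)acrylate). Closure to a trisubstituted butenolide is slow and the allylic bromide may not survive 80 °C. Fallback: close the butenolide without the allylic bromide and build the C11–C13 bond afterwards. It sets out from 19. Acryloyl chloride and Et3N give (3S,4S)-5-bromo-4-[(4-methoxyphenyl)methoxy]hexa-1,5-dien-3-yl prop-2-enoate F8. Second-generation Grubbs catalyst gives (S)-5-[(S)-2-bromo-1-[(4-methoxyphenyl)methoxy]prop-2-en-1-yl]furan-2(5H)-one F9. I2 and pyridine give the 3-iodo derivative of that butenolide F10. Stille coupling with Bu3SnCH2OH (Pd2(dba)3, AsPh3, rt; the iodide reacts before the bromide) gives the 3-(hydroxymethyl) derivative of that butenolide F11. CBr4 and PPh3 then give 22, where the route is rejoined.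

**Further compounds**

F1 | step 13 | (R)-1,1-diethoxy-4-methylhept-6-en-2-yn-4-ol | C=CC[C@@](C#CC(OCC)OCC)(C)O
F2 | step 13 | (R)-6,6-diethoxy-3-hydroxy-3-methylhex-4-ynal | O=CC[C@@](C#CC(OCC)OCC)(C)O
F3 | step 13 | 3,3-diethoxyprop-1-ynyl analogue of 23 | C=C(Br)[C@@H](OCc1ccc(OC)cc1)[C@H]1OC(=O)C(=C)[C@@H]1[C@@H](O)C[C@@](C#CC(OCC)OCC)(C)O
F4 | step 13 | 3,3-diethoxyprop-1-ynyl analogue of 25 | C=C(Br)[C@@H](OCc1ccc(OC)cc1)[C@H]1OC(=O)C(=C)[C@@H]1[C@@H](OC(=O)C(C)=C)C[C@@](C#CC(OCC)OCC)(C)O
F5 | step 13 | ynal analogue of 25 | C=C(Br)[C@@H](OCc1ccc(OC)cc1)[C@H]1OC(=O)C(=C)[C@@H]1[C@@H](OC(=O)C(C)=C)C[C@@](C#CC=O)(C)O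
F6 | step 13 | macrocyclic C3 propargylic alcohol (C3 epimers) | C=C(C)C(=O)O[C@H]1C[C@@](C)(O)C#CC(O)C(=C)[C@@H](OCc2ccc(OC)cc2)[C@H]2OC(=O)C(=C)[C@@H]21
F7 | step 11 | (S)-5-[(S)-2-bromo-1-[(4-methoxyphenyl)methoxy]prop-2-en-1-yl]-3-[(4,4,5,5-tetramethyl-1,3,2-dioxaborolan-2-yl)methyl]furan-2(5H)-one | C=C(Br)[C@@H](OCc1ccc(OC)cc1)[C@H]1OC(=O)C(CB2OC(C)(C)C(C)(C)O2)=C1
F8 | step 10 | (3S,4S)-5-bromo-4-[(4-methoxyphenyl)methoxy]hexa-1,5-dien-3-yl prop-2-enoate | C=C(Br)[C@@H](OCc1ccc(OC)cc1)[C@H](C=C)OC(=O)C=C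
F9 | step 10 | (S)-5-[(S)-2-bromo-1-[(4-methoxyphenyl)methoxy]prop-2-en-1-yl]furan-2(5H)-one | C=C(Br)[C@@H](OCc1ccc(OC)cc1)[C@H]1OC(=O)C=C1
F10 | step 10 | (S)-5-[(S)-2-bromo-1-[(4-methoxyphenyl)methoxy]prop-2-en-1-yl]-3-iodofuran-2(5H)-one | C=C(Br)[C@@H](OCc1ccc(OC)cc1)[C@H]1OC(=O)C(I)=C1
F11 | step 10 | (S)-5-[(S)-2-bromo-1-[(4-methoxyphenyl)methoxy]prop-2-en-1-yl]-3-(hydroxymethyl)furan-2(5H)-one | C=C(Br)[C@@H](OCc1ccc(OC)cc1)[C@H]1OC(=O)C(CO)=C1
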